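Z cannot stand in a flask before L has reached the solution, if J reacts with dissolved L, and each flask here starts with none of L dissolved. We have to choose the temperature for the next run.

all flasks: L 72 mM (held)
- alpha: J 0.25 M; temperature 35 °C; run made earlier
- epsilon: J 0.38 M; temperature 65 °C; run made earlier
- teal: J 0.50 M; temperature 65 °C; time 4.0 min
- ochre: J 0.50 M; temperature 90 °C; time 4.0 min
- red: J 0.50 M; temperature 40 °C; time 4.0 min

- alpha (time / min: Z / %): 3.00: 16.5; 6.00: 37.6; 8.00: 49.9; 12.0: 66.9; 20.0: 84.8
- epsilon (time / min: Z / %): 0.417: 7.2; 0.667: 14.1; 0.833: 19.1; 1.33: 32.4; 2.00: 48.1; 3.00: 68.3; 5.00: 92.8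

(standard deviation of a reading: 0.5 percentage points)

- the analysis behind the earlier runs scatters by 0.5 percentage points, standard deviation
- at the start none of L is in solution

* which flask leads in amount of Z, in percent of the J charged ("all alike" within 1.5 percentage points) (teal / ochre / red / all alike)
* how much Z is there at the end, in percent of the J charged: teal
* how much Z is there at the end, in percent of the J charged: ochre
* how much Z is there at the end, in percent of the J charged: red

Both earlier runs open with a lag. Epsilon then climbs almost straight while alpha falls away nearly first order in J, which we read as two steps in series. We therefore reckon the time to reach a fraction x of the charge as a sum of three terms. These are a lag τ, the gas time x·tg, and the logarithm of one over what remains divided by k′. Here k′ is the pseudo-first-order constant of J in the solution, V is the ceiling on L uptake, and tg is the charge divided by V, the time the gas needs to bring in L for the whole charge at that ceiling, taking one L per J.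

Epsilon's readings at 0.667 min, 2.00 min and 5.00 min give V = 0.151 M min⁻¹, k′ = 1.05 min⁻¹ and τ = 0.168 min. Keeping that V, alpha gives k′ = 0.107 min⁻¹ and τ = 0.964 min.

For our charge the gas time is tg = 3.31 min, shorter than the 4.0 min allowed. Running ln k′ straight against temperature gives 7.08 min⁻¹ for ochre and 0.156 min⁻¹ for red. Teal then needs 3.97 min for 75.0%. Ochre, with epsilon's lag, needs 3.47 min for 90.0%. Red, with alpha's lag, needs 3.64 min for 25.0%. In this reckoning the gas is the rate-limiting step in ochre, while in red the reaction time outweighs it. We would charge ochre.

The forecast also names ochre, with teal 75% (71% to 79%), ochre 96% (87% to 100%) and red 28% (23% to 33%), reading “gas uptake in series with reaction”.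

The flasks give teal 74.5%, ochre 95.0% and red 30.7%, so ochre leads.

    J + E → X (k = 0.0430 L mol⁻¹ s⁻¹, Ea = 68.0 kJ mol⁻¹)
    X → Z (k = 0.0340 s⁻¹, Ea = 92.0 kJ mol⁻¹)
    J + X → Q (k = 0.00250 L mol⁻¹ s⁻¹, Ea = 59.0 kJ mol⁻¹)
    L ⇌ E, rate k4*(csat - [E]) (kL = 0.0330 s⁻¹)
    (constants at 40 °C)

By our tg the Z found costs 3.14 min of gas time in ochre but 1.02 min in red, and at 2.00 min E, the L in solution, stood at 0.00580 M in ochre against 0.0462 M in red. Teal shifts by 5 points if read at 3.66 min or 4.38 min. For red left longer, tg with alpha's lag puts 83.3% at 15.2 min; the flask holds 84.2% at 15 min.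

Readings and results are calculated with made-up constants, noise included.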